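**Retrosynthetic overview**
- Irisoquin-C is a 1,4-benzoquinone (C1=O, C4=O). Its ring consists of two oxygen-bearing alkenes, C2(OH)=C3(n-C19H39) and C5(OMe)=C6(H). It has no stereocentre, so the task is to place four different substituents correctly.
- C1–C2–C3–C4 is treated as a squarate four-carbon unit that already carries the C2 oxygen (masked as O-t-Bu) and the chain. C6–C5 is treated as a 2-methoxyvinyl anion.
- The key disconnection is C4–C5. The hydroquinone comes from a 4-hydroxy-4-(2-methoxyvinyl)cyclobutenone by thermal opening to a dienylketene and 6π closure. This six-membered carbocycle is the only ring formed, and the purchased four-membered ring is consumed in making it.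
- Before the key step, the C3–chain bond is made by Grignard addition to di-tert-butyl squarate followed by transposition, and the C1–C6 bond by vinyllithium addition to the ketone-like carbonyl. After it, the hydroquinone is oxidised to the quinone and the t-Bu ether is cleaved with acid.

Key step: step 5

Assumption: di-tert-butyl squarate, 1-bromononadecane and methyl vinyl ether are taken as catalogue chemicals, and the carbinol centre of the cyclobutenone is carried racemic because aromatisation destroys it.

Step 1
Reactants: 1 1-bromononadecane
Product: 2 nonadecylmagnesium bromide (titrated THF solution kept warm)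
Conditions: Mg turnings, I2 (cat.), THF, 45 °C
Reagents that add atoms: magnesium, [Mg]
Why: Grignard reagent formation by insertion of magnesium into an unhindered primary C–Br bond is routine, slow addition of 1 should hold back Wurtz coupling, and warm THF should keep the waxy reagent dissolved.

Step 2
Reactants: 2 nonadecylmagnesium bromide; 3 di-tert-butyl squarate (3,4-di-tert-butoxycyclobut-3-ene-1,2-dione)
Product: 6 3-tert-butoxy-4-nonadecylcyclobut-3-ene-1,2-dione, via bromomagnesium alkoxide 4 (not isolated), via tertiary trifluoroacetate 5 (not isolated)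
Conditions: 2 added to 3, THF, −40 °C; then (CF3CO)2O, −78 → 0 °C; cold aq. NaHCO3
Reagents that add atoms: none
Why: The Grignard reagent should add 1,2 to one of the two equivalent carbonyls of 3, and acylation of alkoxide 4 makes its oxygen a leaving group, so that 5 ionises to an alkoxy-stabilised cyclobutenyl cation that sheds the tert-butyl group of the oxygen next to the old ketone as isobutene (the standard squarate-to-alkylcyclobutenedione transposition), while starting from the alkoxide and quenching cold keeps the acid level low enough for the second tert-butyl ether to survive.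

Step 3
Reactants: 7 methyl vinyl ether
Product: 9 (Z)-1-bromo-2-methoxyethene, via 1,2-dibromo-1-methoxyethane 8 (not isolated)
Conditions: Br2, CH2Cl2, −78 °C; cold evaporation; PhNEt2, 90–100 °C, product distilled out, then fractionated
Reagents that add atoms: bromine, BrBr
Why: Bromine adds across the electron-rich enol ether and the amine then removes HBr through the easily ionised α-bromo ether (bromination–dehydrobromination), with the cis effect of 1-alkoxy-2-haloethenes favouring the Z isomer, which fractional distillation should free of E isomer.

Step 4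
Reactants: 9 (Z)-1-bromo-2-methoxyethene; 6 3-tert-butoxy-4-nonadecylcyclobut-3-ene-1,2-dione
Product: 11 racemic 3-tert-butoxy-4-hydroxy-4-[(Z)-2-methoxyvinyl]-2-nonadecylcyclobut-2-en-1-one, via (Z)-2-methoxyvinyllithium 10 (not isolated)
Conditions: 9, n-BuLi, Et2O, −80 °C; then 6 in dilute THF, −78 °C; sat. aq. NH4Cl at −78 °C, NaHCO3 wash; short column on Et3N-deactivated SiO2 or used crude
Reagents that add atoms: none
Why: Bromine–lithium exchange goes with retention to the internally O–Li coordinated 10, in which the syn arrangement of Li and OMe slows β-elimination, and its 1,2-addition should take the carbonyl flanked by the tert-butoxy carbon because the other carbonyl is deactivated as a vinylogous ester; the carbinol centre forms racemic and is erased in step 5.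

Step 5
Reactants: 11 racemic 3-tert-butoxy-4-hydroxy-4-[(Z)-2-methoxyvinyl]-2-nonadecylcyclobut-2-en-1-one
Product: 14 2-tert-butoxy-5-methoxy-3-nonadecylbenzene-1,4-diol, via dienylketene 12 (not isolated), via cyclohexadienone 13 (not isolated)
Conditions: toluene (degassed, 0.01 M), 110 °C, Ar, base-washed glassware; evaporated under Ar
Reagents that add atoms: none
Why: Heating breaks the C1–C4 bond of the cyclobutenone in a conrotatory 4π electrocyclic opening, and the C4 hydroxyl, as the better donor, rotates outward, so the methoxyvinyl arm of 12 lies on the same side of the new enol double bond as the ketene. The ketene carbon (future quinone C4) then bonds to the methoxy-bearing vinyl terminus (future C5) in a thermal disrotatory 6π electrocyclisation, which is the only ring closure of the step and gives the six-membered carbocycle 13. A proton shift from C6 of 13 to oxygen aromatises the ring to 14, which removes the one transient sp3 centre and the enol ether geometry, so no stereocentre has to be controlled. This is the Moore rearrangement of 4-alkenyl-4-hydroxycyclobutenones, applied here to a 3-tert-butoxy substrate carrying a β-alkoxyvinyl arm. The substitution pattern is inherited rather than chosen in this step, because the chain sits next to the ketene carbon and the tert-butoxy group next to the carbinol carbon, which allows only the 2-O-t-Bu, 3-alkyl, 5-OMe arrangement. The selectivity still needed is outward rotation of OH (secured by its donor character), aromatisation of 13 ahead of loss of methanol, and survival of the tert-butyl ether, for which an acid-free, aprotic, dilute medium is chosen.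

Step 6
Reactants: 14 2-tert-butoxy-5-methoxy-3-nonadecylbenzene-1,4-diol
Product: 15 2-tert-butoxy-5-methoxy-3-nonadecylcyclohexa-2,5-diene-1,4-dione
Conditions: Ag2O, Na2SO4, Et2O, rt, dark
Reagents that add atoms: none
Why: Two-electron hydroquinone-to-quinone oxidation of this very electron-rich diol by Ag2O runs under neutral anhydrous conditions that touch neither ether.

Step 7
Reactants: 15 2-tert-butoxy-5-methoxy-3-nonadecylcyclohexa-2,5-diene-1,4-dione
Product: 16 irisoquin-C (2-hydroxy-5-methoxy-3-nonadecylcyclohexa-2,5-diene-1,4-dione)
Conditions: CF3CO2H, CH2Cl2, 0 °C → rt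
Reagents that add atoms: none
Why: Acidolysis of the tert-butyl vinylogous ester proceeds through the tert-butyl cation with loss of isobutene, whereas the methyl ether cannot ionise and, with no water present, cannot be hydrolysed.

**Compound list**
1 | 1-bromononadecane | CCCCCCCCCCCCCCCCCCCBr | starting material
2 | nonadecylmagnesium bromide | CCCCCCCCCCCCCCCCCCC[Mg]Br | intermediate
3 | di-tert-butyl squarate (3,4-di-tert-butoxycyclobut-3-ene-1,2-dione) | CC(C)(C)OC1=C(OC(C)(C)C)C(=O)C1=O | starting material
4 | bromomagnesium 2,3-di-tert-butoxy-1-nonadecyl-4-oxocyclobut-2-en-1-olate (racemic) | CCCCCCCCCCCCCCCCCCCC1(O[Mg]Br)C(OC(C)(C)C)=C(OC(C)(C)C)C1=O | intermediate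
5 | 2,3-di-tert-butoxy-1-nonadecyl-4-oxocyclobut-2-en-1-yl trifluoroacetate (racemic) | CCCCCCCCCCCCCCCCCCCC1(OC(=O)C(F)(F)F)C(OC(C)(C)C)=C(OC(C)(C)C)C1=O | intermediate
6 | 3-tert-butoxy-4-nonadecylcyclobut-3-ene-1,2-dione | CCCCCCCCCCCCCCCCCCCC1=C(OC(C)(C)C)C(=O)C1=O | intermediate
7 | methyl vinyl ether (methoxyethene) | COC=C | starting material
8 | 1,2-dibromo-1-methoxyethane (racemic) | COC(Br)CBr | intermediate
9 | (Z)-1-bromo-2-methoxyethene | CO/C=C\Br | intermediate
10 | (Z)-2-methoxyvinyllithium | CO/C=C\[Li] | intermediate
11 | 3-tert-butoxy-4-hydroxy-4-[(Z)-2-methoxyvinyl]-2-nonadecylcyclobut-2-en-1-one (racemic) | CCCCCCCCCCCCCCCCCCCC1=C(OC(C)(C)C)C(O)(/C=C\OC)C1=O | intermediate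
12 | (3Z,5Z)-3-tert-butoxy-4-hydroxy-6-methoxy-2-nonadecylhexa-1,3,5-trien-1-one (dienylketene) | CCCCCCCCCCCCCCCCCCCC(=C=O)/C(OC(C)(C)C)=C(O)\C=C/OC | intermediate
13 | 3-tert-butoxy-4-hydroxy-6-methoxy-2-nonadecylcyclohexa-2,4-dien-1-one (racemic) | CCCCCCCCCCCCCCCCCCCC1=C(OC(C)(C)C)C(O)=CC(OC)C1=O | intermediate
14 | 2-tert-butoxy-5-methoxy-3-nonadecylbenzene-1,4-diol | CCCCCCCCCCCCCCCCCCCc1c(O)c(OC)cc(O)c1OC(C)(C)C | intermediate
15 | 2-tert-butoxy-5-methoxy-3-nonadecylcyclohexa-2,5-diene-1,4-dione | CCCCCCCCCCCCCCCCCCCC1=C(OC(C)(C)C)C(=O)C=C(OC)C1=O | intermediate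
16 | irisoquin-C (2-hydroxy-5-methoxy-3-nonadecylcyclohexa-2,5-diene-1,4-dione) | CCCCCCCCCCCCCCCCCCCC1=C(O)C(=O)C=C(OC)C1=O | target

Total step count: 7. Longest linear sequence: 6 steps (1 → 2 → 6 → 11 → 14 → 15 → 16).

**Steps most likely to fail**

Step 5.
- Risks: Dienone 13 may expel methanol faster than it shifts its proton. Part of the material may open with the hydroxyl turning inward, so that the ketene is captured as a lactone. The closure may be slowed because the Z-methoxy group sits on the inside of the triene terminus. Isobutene may be lost on long heating.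
- Fallback (sets out from 1, comes back at 16): the six-membered ring is bought as an arene instead of being built.
- 1,2,4,5-Tetramethoxybenzene is lithiated between two methoxy groups (n-BuLi, THF, 0 °C to rt) to 2,3,5,6-tetramethoxyphenyllithium F1. F1 is alkylated with 1 (THF/DMPU) to 1,2,4,5-tetramethoxy-3-nonadecylbenzene F2.
- Oxidative demethylation with (NH4)2Ce(NO3)6 in MeCN/H2O should give 2,5-dimethoxy-3-nonadecylcyclohexa-2,5-diene-1,4-dione F3.
- NaOH in aqueous EtOH, then acid, hydrolyses both vinylogous esters to 2,5-dihydroxy-3-nonadecylcyclohexa-2,5-diene-1,4-dione F4.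
- MeOH with catalytic H2SO4 should re-etherify only the C5 hydroxyl, whose carbon has a C–H neighbour. C2 is shielded by the chain, so this gives 16.

Step 4.
- Risks: The vinyllithium may lose lithium methoxide by β-elimination before it adds. The long-chain dione may crystallise out at −78 °C. Some attack may fall on the vinylogous ester carbonyl. The adduct may undergo acid-triggered allylic transposition to an enal during work-up or chromatography.
- Fallback (sets out from 9 and 6, comes back at 11): the two-carbon unit is brought in as an alkyne and reduced afterwards.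
- Two equivalents of LiN(iPr)2 (THF, −78 → 0 °C) effect anti elimination of HBr from 9 and deprotonate the resulting alkyne, giving lithium methoxyacetylide F5. This nucleophile cannot β-eliminate and tolerates the higher temperature at which 6 stays in solution.
- Addition of F5 to the same carbonyl of 6, with an NH4Cl quench, should give racemic 3-tert-butoxy-4-hydroxy-4-(methoxyethynyl)-2-nonadecylcyclobut-2-en-1-one F6.
- Syn semihydrogenation at rt (H2, Pd on CaCO3 poisoned with Pb(OAc)2, quinoline, EtOAc) should deliver the Z enol ether 11. The tetrasubstituted ring alkene should not react.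

Step 2.
- Risks: The poorly soluble Grignard reagent may add sluggishly to the hindered squarate or add twice. The second tert-butyl group may be lost while the trifluoroacetate collapses.
- Fallback (sets out from 2, comes back at 6): the chain is installed on an unhindered squarate and the tert-butyl group is put on last.
- Reagent 2 is added to dimethyl squarate (THF, −40 °C, NH4Cl quench) to give racemic 4-hydroxy-2,3-dimethoxy-4-nonadecylcyclobut-2-en-1-one F7.
- Concentrated HCl in CH2Cl2 transposes F7 to 3-methoxy-4-nonadecylcyclobut-3-ene-1,2-dione F8.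
- Aqueous HCl in THF at reflux hydrolyses the vinylogous ester to 3-hydroxy-4-nonadecylcyclobut-3-ene-1,2-dione F9.
- This strong acid is O-alkylated without added catalyst by tert-butyl 2,2,2-trichloroacetimidate (CH2Cl2/cyclohexane, rt). The two reactive oxygens of its anion are equivalent, so 6 is the only ether expected.

**Further compounds**
F1 | step 5 | 2,3,5,6-tetramethoxyphenyllithium | COc1cc(OC)c(OC)c([Li])c1OC
F2 | step 5 | 1,2,4,5-tetramethoxy-3-nonadecylbenzene | CCCCCCCCCCCCCCCCCCCc1c(OC)c(OC)cc(OC)c1OC
F3 | step 5 | 2,5-dimethoxy-3-nonadecylcyclohexa-2,5-diene-1,4-dione | CCCCCCCCCCCCCCCCCCCC1=C(OC)C(=O)C=C(OC)C1=O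
F4 | step 5 | 2,5-dihydroxy-3-nonadecylcyclohexa-2,5-diene-1,4-dione | CCCCCCCCCCCCCCCCCCCC1=C(O)C(=O)C=C(O)C1=O
F5 | step 4 | lithium methoxyacetylide | COC#C[Li]
F6 | step 4 | 3-tert-butoxy-4-hydroxy-4-(methoxyethynyl)-2-nonadecylcyclobut-2-en-1-one (racemic) | CCCCCCCCCCCCCCCCCCCC1=C(OC(C)(C)C)C(O)(C#COC)C1=O
F7 | step 2 | 4-hydroxy-2,3-dimethoxy-4-nonadecylcyclobut-2-en-1-one (racemic) | CCCCCCCCCCCCCCCCCCCC1(O)C(OC)=C(OC)C1=O
F8 | step 2 | 3-methoxy-4-nonadecylcyclobut-3-ene-1,2-dione | CCCCCCCCCCCCCCCCCCCC1=C(OC)C(=O)C1=O
F9 | step 2 | 3-hydroxy-4-nonadecylcyclobut-3-ene-1,2-dione | CCCCCCCCCCCCCCCCCCCC1=C(O)C(=O)C1=O
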